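## Retrosynthetic overview
1. Agrimol C is cut at both ArCH2–Ar bonds, made in the last step. This gives 2 × outer monomer, 2 × CH2O and central phlorbutyrophenone, joined by a Mannich base/o-quinone methide relay.
2. The outer monomer is cut at its aryl C6–OH bond, made by ketone-directed C–H hydroxylation of the 4-hydroxy-2-methoxy-3-methyl ketone.
3. Key bond: the ArO–CH3 bond at the chelated, hindered OH between acyl and methyl. It is made by chelation-gated Cu-catalysed O-methylation of 2,4-dihydroxy-3-methylbutyrophenone.
4. Both aryl ketones come from Friedel–Crafts acylation of 2-methylresorcinol or phloroglucinol with butyric acid.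
5. No ring is formed. All three benzene rings are bought and are joined outer–central–outer in the final step.

Assumption: the SMILES contains no stereocentre and no stable stereoaxis, so Agrimol C is achiral and there is no configuration to set.

## Route

Step 1
Reactants: 1 2-methylresorcinol; 2 butyric acid
Product: 3 1-(2,4-dihydroxy-3-methylphenyl)butan-1-one
Conditions: BF3·OEt2 (solvent), 2 (1.1 equiv), 90 °C, 2 h; then H2O
Reagents that add atoms: none
Why: This is a Nencki-type Friedel–Crafts acylation, in which only the two equivalent positions ortho/para to the OH groups are activated, the chelated o-hydroxyaryl ketone resists a second acylation, and no stereocentre is involved.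

Step 2
Reactants: 3 1-(2,4-dihydroxy-3-methylphenyl)butan-1-one
Product: 4 1-(4-hydroxy-2-methoxy-3-methylphenyl)butan-1-one
Conditions: Cu(OAc)2 (20 mol %), 1,10-phenanthroline (20 mol %), MeB(OH)2 (2.5 equiv, portionwise), no added base, O2 (1 atm), DCE, 60 °C
Reagents that add atoms: methylboronic acid CB(O)O
Why: Proposed new method: chelation-gated Chan–Lam O-methylation, in which, without external base, only the 2-OH can be cuprated, because acetate-assisted deprotonation closes a six-membered O,O-chelate with the ketone (as in Cu(II) 2-acylphenolates) while the more acidic but non-chelating 4-OH stays protonated; phenanthroline blocks the inert bis(acylphenolato)copper resting state; transmetalation from MeB(OH)2, aerobic oxidation to Cu(III)(CH3)(OAr) and C–O reductive elimination inside the chelate bay (away from the 3-methyl group) form the hindered ArO–CH3 bond; product 4 can no longer chelate, so it leaves copper and is not methylated again; the closest known reaction type is the Chan–Lam oxidative O-methylation (and O-cyclopropylation) of simple phenols and carboxylic acids with alkylboron reagents, which has not been shown to select a chelated OH over a free phenolic OH; no stereocentre is formed.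

Step 3
Reactants: 4 1-(4-hydroxy-2-methoxy-3-methylphenyl)butan-1-one
Product: 7 1-(4,6-dihydroxy-2-methoxy-3-methylphenyl)butan-1-one, via aryl trifluoroacetate 5 (not isolated), via bis(trifluoroacetate) 6 (not isolated)
Conditions: [RuCl2(p-cymene)]2 (2.5 mol %), PhI(OCOCF3)2 (1.5 equiv), TFA/TFAA 3:1, 80 °C; then THF/H2O, rt
Reagents that add atoms: [bis(trifluoroacetoxy)iodo]benzene O=C(OI(OC(=O)C(F)(F)F)c1ccccc1)C(F)(F)F; trifluoroacetic anhydride O=C(OC(=O)C(F)(F)F)C(F)(F)F (its atoms stay only in 5 and 6)
Why: This is a ketone-directed Ru(II)-catalysed ortho-C–H oxygenation, in which TFAA first masks the free phenol as the oxidation-resistant ester 5, the carbonyl oxygen (held anti to the 2-OMe) steers metalation to the only ortho C–H, I(III) oxidation and C–O reductive elimination give 6, and water cleaves both labile aryl trifluoroacetates.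

Step 4
Reactants: 8 phloroglucinol; 2 butyric acid
Product: 9 1-(2,4,6-trihydroxyphenyl)butan-1-one (phlorbutyrophenone)
Conditions: BF3·OEt2 (solvent), 2 (1.0 equiv), 85 °C, 2 h; then H2O
Reagents that add atoms: none
Why: This is a Friedel–Crafts acylation of a C3-symmetric arene, where all three positions are equivalent and one equivalent of acid plus deactivation by the first acyl group stops the reaction at the monoketone.

Step 5
Reactants: 7 1-(4,6-dihydroxy-2-methoxy-3-methylphenyl)butan-1-one (2.1 equiv); 9 phlorbutyrophenone (1.0 equiv)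
Product: 13 Agrimol C, via Mannich base 10 (not isolated), via o-quinone methide 11 (not isolated), via mono-bridged dimer 12 (not isolated)
Conditions: 7, 37% aq CH2O (2.1 equiv), 40% aq Me2NH (2.1 equiv), 1,4-dioxane, 0 °C to rt, 2 h; then 9, 90 °C, N2 sweep, 6 h; AcOH quench
Reagents that add atoms: formaldehyde C=O; dimethylamine CNC (its atoms stay only in 10)
Why: A Mannich reaction at the only free ring carbon of 7, followed by thermal loss of Me2NH, gives o-quinone methide 11, which is trapped in turn by the two nucleophilic ring carbons of 9 (vinylogous Michael/Friedel–Crafts alkylation); the electrophile has no free ring C–H and the nucleophile has exactly two, so only the 2:1 trimer builds up, and no stereocentre is formed.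

## Compound list
1 | 2-methylresorcinol (2-methylbenzene-1,3-diol) | Cc1c(O)cccc1O | starting material
2 | butyric acid | CCCC(=O)O | starting material
3 | 1-(2,4-dihydroxy-3-methylphenyl)butan-1-one | CCCC(=O)c1ccc(O)c(C)c1O | intermediate
4 | 1-(4-hydroxy-2-methoxy-3-methylphenyl)butan-1-one | CCCC(=O)c1ccc(O)c(C)c1OC | intermediate
5 | 4-butanoyl-3-methoxy-2-methylphenyl trifluoroacetate | CCCC(=O)c1ccc(OC(=O)C(F)(F)F)c(C)c1OC | intermediate
6 | 4-butanoyl-5-methoxy-6-methylbenzene-1,3-diyl bis(trifluoroacetate) | CCCC(=O)c1c(OC(=O)C(F)(F)F)cc(OC(=O)C(F)(F)F)c(C)c1OC | intermediate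
7 | 1-(4,6-dihydroxy-2-methoxy-3-methylphenyl)butan-1-one | CCCC(=O)c1c(O)cc(O)c(C)c1OC | intermediate
8 | phloroglucinol (benzene-1,3,5-triol) | Oc1cc(O)cc(O)c1 | starting material
9 | 1-(2,4,6-trihydroxyphenyl)butan-1-one | CCCC(=O)c1c(O)cc(O)cc1O | intermediate
10 | 1-{3-[(dimethylamino)methyl]-2,4-dihydroxy-6-methoxy-5-methylphenyl}butan-1-one | CCCC(=O)c1c(O)c(CN(C)C)c(O)c(C)c1OC | intermediate
11 | 2-butanoyl-5-hydroxy-3-methoxy-4-methyl-6-methylidenecyclohexa-2,4-dien-1-one | C=C1C(=O)C(C(=O)CCC)=C(OC)C(C)=C1O | intermediate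
12 | 1-{3-[(3-butanoyl-2,6-dihydroxy-4-methoxy-5-methylphenyl)methyl]-2,4,6-trihydroxyphenyl}butan-1-one | CCCC(=O)c1c(O)cc(O)c(Cc2c(O)c(C)c(OC)c(C(=O)CCC)c2O)c1O | intermediate
13 | Agrimol C, 1-{3,5-bis[(3-butanoyl-2,6-dihydroxy-4-methoxy-5-methylphenyl)methyl]-2,4,6-trihydroxyphenyl}butan-1-one (achiral) | CCCC(=O)c1c(O)c(Cc2c(O)c(C)c(OC)c(C(=O)CCC)c2O)c(O)c(Cc2c(O)c(C)c(OC)c(C(=O)CCC)c2O)c1O | target

## Step count
Total step count: 5. Longest linear sequence: 4 (steps 1, 2, 3, 5).

## Steps most likely to fail

**Step 2 (proposed new step).**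
- Risk: the free 4-OH may also be methylated, or copper may rest as an unreactive chelate.
- Fallback (known chemistry): it sets out from 3 and comes back at 4.
- The non-chelated 4-OH of 3 is benzylated (BnBr, K2CO3, acetone, reflux) to 1-[4-(benzyloxy)-2-hydroxy-3-methylphenyl]butan-1-one F1.
- The remaining chelated OH is then forced to react with excess MeI/K2CO3 in DMF at 60 °C, giving 1-[4-(benzyloxy)-2-methoxy-3-methylphenyl]butan-1-one F2.
- Hydrogenolysis (H2, Pd/C, EtOAc) returns 4.

**Step 3.**
- Risk: the ketone is twisted by the flanking OMe, and the I(III) oxidant may attack the α-CH2 or ring C5.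
- Fallback: it needs no C–H oxygenation. It sets out from 9 and comes back at 7.
- C-methylation of 9 (MeI 1.0 equiv, NaOMe, MeOH) gives 1-(2,4,6-trihydroxy-3-methylphenyl)butan-1-one F3.
- MOMCl (2.2 equiv)/iPr2NEt caps the two more accessible OH groups. The chelated OH next to the methyl group is left free, giving 1-[2-hydroxy-4,6-bis(methoxymethoxy)-3-methylphenyl]butan-1-one F4.
- MeI/K2CO3/DMF gives 1-[2-methoxy-4,6-bis(methoxymethoxy)-3-methylphenyl]butan-1-one F5.
- HCl/MeOH at 50 °C releases 7.

**Step 5.**
- Risk: the amine base may cause methylene scrambling (retro-Michael exchange to symmetric dimers), and the second alkylation may stay incomplete.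
- Fallback: the roles of the partners are reversed and the medium is acidic. It sets out from 9 and comes back at 13.
- 9 is treated with CH2O/Me2NH (2.2 equiv each), and the electrophile 1-{3,5-bis[(dimethylamino)methyl]-2,4,6-trihydroxyphenyl}butan-1-one F6 is isolated.
- F6 is heated with 7 (2.2 equiv) in AcOH/NaOAc at 70 °C.
- The coupling passes through the half-coupled amine 1-{3-[(3-butanoyl-2,6-dihydroxy-4-methoxy-5-methylphenyl)methyl]-5-[(dimethylamino)methyl]-2,4,6-trihydroxyphenyl}butan-1-one F7 and ends at 13.

## Further compounds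
F1 | step 2 | 1-[4-(benzyloxy)-2-hydroxy-3-methylphenyl]butan-1-one | CCCC(=O)c1ccc(OCc2ccccc2)c(C)c1O
F2 | step 2 | 1-[4-(benzyloxy)-2-methoxy-3-methylphenyl]butan-1-one | CCCC(=O)c1ccc(OCc2ccccc2)c(C)c1OC
F3 | step 3 | 1-(2,4,6-trihydroxy-3-methylphenyl)butan-1-one | CCCC(=O)c1c(O)cc(O)c(C)c1O
F4 | step 3 | 1-[2-hydroxy-4,6-bis(methoxymethoxy)-3-methylphenyl]butan-1-one | CCCC(=O)c1c(OCOC)cc(OCOC)c(C)c1O
F5 | step 3 | 1-[2-methoxy-4,6-bis(methoxymethoxy)-3-methylphenyl]butan-1-one | CCCC(=O)c1c(OCOC)cc(OCOC)c(C)c1OC
F6 | step 5 | 1-{3,5-bis[(dimethylamino)methyl]-2,4,6-trihydroxyphenyl}butan-1-one | CCCC(=O)c1c(O)c(CN(C)C)c(O)c(CN(C)C)c1O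
F7 | step 5 | 1-{3-[(3-butanoyl-2,6-dihydroxy-4-methoxy-5-methylphenyl)methyl]-5-[(dimethylamino)methyl]-2,4,6-trihydroxyphenyl}butan-1-one | CCCC(=O)c1c(O)c(CN(C)C)c(O)c(Cc2c(O)c(C)c(OC)c(C(=O)CCC)c2O)c1O
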